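Numbering used throughout: ring A is C1–C2–C3–C4–C5–C10, ring B is C5–C6–C7–C8–C9–C10, C11 is the formyl carbon on C9 and C12 the ester carbon on C8. β is the face of the C10 methyl group.

## Analysis of the target

The target is a drimane-like trans-decalin with a C7=C8 enoate (C12 methyl ester), a formyl group (C11) on C9 and an (E)-4-hydroxy-4-methylpent-2-enyl chain on C4. It has six stereocentres: C1 (α-OH, axial), C3 (β-Cl, equatorial), C4 (quaternary, β-methyl axial, α side chain), C5 (α-H), C10 (quaternary, β-methyl) and C9 (β-CHO, equatorial). The two methyl groups on C4 and C10 are 1,3-diaxial, and C4–C5–C10 is a contiguous array with two quaternary carbons. The sensitive groups are the β,γ-unsaturated aldehyde (H-9 is α to the aldehyde and allylic to the enoate, so it epimerises and the double bond can move to C8=C9), the tertiary allylic alcohol (ionises in acid) and the secondary chloride on a carbon next to quaternary C4 (hard to make by displacement, prone to elimination). With 1α-O axial and C11 equatorial the two successive torsions O1–C1–C10–C9 and C1–C10–C9–C11 have the same sign, so a 1,11-lactol cannot close; it would close at once if C9 epimerised. C11 and C12 must end at different oxidation levels although they sit on neighbouring carbons. The strategy rests on the fact that C11 and C12 are 1,4-related through the C8–C9 bond, which joins two carbons that are each α to a carboxyl carbon, while ring A already holds the C5 and C10 substituents trans.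

## Retrosynthetic reasoning

**Side chain and O1 (38 back to 35 and 36).** The O1–Si bond of 37 is cleaved last, and the side-chain C=C bond is cut by a retro cross-metathesis to the allyl group of 35 and the tertiary allylic alcohol 36. The cut is placed there because the allyl group is inert to all the anionic and oxidative chemistry before it, whereas the tertiary allylic alcohol is not. The forward step has to give the E-alkene and leave the aldehyde and the trisubstituted enoate alone.

**C11 oxidation level (35 back to 33 and 31).** The formyl group is traced to the acid 33 and that to the tert-butyl ester 31. The reduction has to stop at the aldehyde: a C11 alcohol would close a five-membered lactone onto the C12 ester (O–C11–C9–C8–C12), and a borane reduction of the acid would also attack the allyl group. Two different ester alkyl groups are what keep C11 and C12 apart.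

**C7=C8 double bond (31 back to 30 and 26).** The unsaturation is removed to give the saturated diester 26. Dehydrogenation through the C8 ester enolate can eliminate towards C7 or C9, so the forward plan accepts the C8=C9 isomer 30 and moves the double bond by base equilibration. The tetrasubstituted C8=C9 alkene holds C11 in the plane beside C1 and its axial silyloxy group, so C7=C8 with an equatorial 9β-ester should be the stable arrangement. This also means that the configuration at C8 and C9 in 26 does not matter.

**Ring B (26 back to 24).** The C8–C9 bond is cut. Both carbons are nucleophilic α-carbons of esters, so no ordinary donor–acceptor pairing makes this bond, but an oxidative union of two enolates does. What remains is ring A with a butanoate arm on C5 and a tert-butyl acetate arm on C10, a monocyclic problem in which all other stereocentres are already set. The forward step has to close a six-membered ring in preference to intermolecular coupling.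

**C3–Cl and C1–O (24 back to 22, 21, 20 and 19).** The C–Cl bond is cut to the 3α-alcohol 22, so the chloride enters with inversion. It is introduced before ring closure because an equatorial 3β-chloride lets ring A adopt the chair with both arms equatorial, whereas a 3α-silyl ether would be 1,3-diaxial to the 1α-silyl ether. It cannot be introduced earlier, because the 3α-oxygen is needed to steer the C5 stereocentre and because a leaving group at C3 next to the C1 ketone of 19 would simply eliminate. The C1–H bond comes from reduction of ketone 19, and two different silyl groups (21) allow O3 to be freed alone.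

**Both arms (19 back to 12, 13 and 16).** The C5–C6 and C10–C9 bonds are cut together: conjugate addition to enone 12 at C5, then alkylation of the resulting C10 enolate with 16. The 3α-silyloxy group sits at position 5 of the cyclohexenone and sends the nucleophile to the opposite (β) face; the new C5 arm then sends the electrophile to the α face. This gives the trans arms and the C10 quaternary centre in two operations. The butanoate arm is carried as orthoester 13, because a free ester would not survive regeneration of the enolate and could be attacked by the C10 enolate in a six-membered Claisen closure.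

**Enone 12 (back to 11, 9, 8, 6 and 4).** Enone 12 has its carbonyl at C1, whereas the chiral building block has it at C5. A 1,3-carbonyl transposition (epoxy ketone 9 to allylic alcohol 11) moves the oxygen, and the C10–CH3 bond is cut back to ketone 4, where C10 is the only enolisable position.

**Ring A stereocentres (4 back to 3, 2 and 1).** C3 and C4 are set together by reduction of one of the two enantiotopic carbonyl groups of dione 2; the C4–allyl bond is cut back to 1. The needed isomer 3 has OH and allyl cis, which is the normal outcome of hydride attack anti to the larger group.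

## Alternatives that were turned down

**Alternative 1:** The disconnection cuts C5–C10 and C8–C9 in one retro-[4+2] step and opens both rings. Forward, a Lewis-acid-promoted intramolecular Diels–Alder reaction adds an enal dienophile (C9=C10, also conjugated to the C1 ketone) to an (E,E)-diene (C5 to C8) through the C1–C4 tether and gives A1, a trans-fused octalin aldehyde with a C6=C7 alkene, a C1 ketone, a 3β-silyl ether and C12 as a PMB ether.
- For: two rings, two C–C bonds and four stereocentres (C5, C8, C9, C10, including the C10 quaternary carbon) arise at once, and C11 arrives as the aldehyde. On bond economy this is stronger than the chosen key step, which makes one bond and one ring.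
- Against: C3 and C4 must be set on an open chain, and they are the only control over the face of the cycloaddition. The diene terminus C5 is attached to quaternary C4 and the dienophile is trisubstituted and doubly activated, so reactivity and endo/exo control are open questions. A1 still needs deprotection, two oxidations and esterification at C12, migration of C6=C7 into conjugation past an epimerisable C9 aldehyde, reduction at C1, and introduction of chlorine at C3 with overall retention.
- Comparison: the chosen route sets every ring A centre on a ring with cyclic stereocontrol, its key step needs no stereoselectivity, and C11 and C12 are differentiated from the start.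

**Alternative 2:** The disconnection cuts C9–C10 and C7–C8 and uses O1 as a tether. Forward, a thermal intramolecular Diels–Alder reaction of an O1-bound alkyne diester unit with a ring A diene (C10=C5–C6=C7) gives A2, a tricyclic γ-lactone with C5=C6 and C8=C9 alkenes.
- For: the tether fixes regiochemistry and delivers the dienophile to the α face of C10, so the quaternary centre is set by the existing C1 stereocentre. C11 (lactone) and C12 (methyl ester) are differentiated at least as cleanly as by two ester types, and no strong base is needed.
- Against: the diene terminus C10 is fully substituted, so the cycloaddition must form a quaternary carbon at a hindered position. A2 then needs C5=C6 reduced from the α face in the presence of the allyl group, which any hydrogenation would take first. It also needs C8=C9 moved to C7=C8 with C11 on the β face of C9, but the lactone ties C11 to the α face through O1, so it must be opened first. Finally the lactone carbonyl must be brought to the aldehyde level beside a methyl ester.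
- Comparison: the chosen route has the trans ring fusion preset by ring A and obtains C9 by simple equilibration, at the cost of a longer preparation of ring A.

**Alternative 3:** The disconnection cuts C1–C2 and C3–Cl and forms ring A last on a complete ring B. Forward, a tin Lewis acid activates a C1 aldehyde on C10, the terminal carbon of a vinyl group on C4 attacks it, and chloride captures the C3 cation to give A3, a trans-decalin 1α-ol 3β-chloride carrying a C8 enol triflate, a silylated C11 alcohol and an ethyl acetate arm on C4.
- For: the C–Cl bond and the C1 hydroxyl are made in the ring-forming step, with chloride equatorial through a chair closure. This avoids displacement at the hindered C3, which is the weakest ordinary step of the chosen route; on this point the alternative is clearly stronger.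
- Against: the C3 cation is secondary and flanked by quaternary C4, so a 1,2-shift or proton loss competes with chloride capture. The substrate needs vicinal quaternary C4 and C10 with vinyl and formyl groups on ring B, and the key step does not help to build them. Afterwards the side chain must be grown from the acetate arm, C12 brought in by carbonylation of the triflate and C11 oxidised.
- Comparison: the chosen route avoids cation chemistry next to a quaternary carbon and has the side-chain handle and both carboxyl carbons in place at ring closure; it pays for this with the displacement at C3.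

Key step: step 15

Remark: the absolute sense of step 2 is taken from the usual oxazaborolidine model and should give the enantiomer of the yeast-derived (2S,3S)-ketol; if the model fails, the other catalyst enantiomer is used.

## Route

Step 1
Reactants: 1 2-methylcyclohexane-1,3-dione
Product: 2 2-methyl-2-(prop-2-enyl)cyclohexane-1,3-dione
Conditions: allyl bromide, 1 M aq. NaOH, rt
Reagents that add atoms: allyl bromide, C=CCBr
Why: C-alkylation of the cyclic 1,3-diketone enolate by an allylic halide; the alkylated carbon is the future C4 and is not yet stereogenic.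

Step 2
Reactants: 2 2-methyl-2-(prop-2-enyl)cyclohexane-1,3-dione
Product: 3 (2R,3R)-3-hydroxy-2-methyl-2-(prop-2-enyl)cyclohexan-1-one
Conditions: (S)-2-methyl-CBS-oxazaborolidine (20 mol %), catecholborane (1.0 equiv), toluene, −78 → −40 °C; aqueous work-up
Reagents that add atoms: none
Why: Corey–Bakshi–Shibata reduction of one of two enantiotopic carbonyl groups: the catalyst distinguishes the quaternary flank from the methylene flank and should give the (R)-carbinol, while hydride approach anti to the larger allyl group decides which carbonyl reacts, so that OH and allyl are cis (3α-OH, 4α-allyl, 4β-methyl). One equivalent of hydride limits diol formation.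

Step 3
Reactants: 3 (2R,3R)-3-hydroxy-2-methyl-2-(prop-2-enyl)cyclohexan-1-one
Product: 4 (2R,3R)-2-methyl-2-(prop-2-enyl)-3-(triethylsilyloxy)cyclohexan-1-one
Conditions: Et3SiCl, imidazole, DMF, 0 °C → rt
Reagents that add atoms: chlorotriethylsilane, CC[Si](Cl)(CC)CC
Why: Silylation of a secondary alcohol under non-basic conditions, which avoids retro-aldol opening of the β-hydroxy ketone; the triethylsilyl group can later be removed beside a tert-butyldimethylsilyl ether.

Step 4
Reactants: 4 (2R,3R)-2-methyl-2-(prop-2-enyl)-3-(triethylsilyloxy)cyclohexan-1-one
Product: 6 C10-methyl ketone (2-allyl-2,6-dimethyl-3-triethylsilyloxycyclohexanone; both C10 epimers), via lithium enolate 5 (not isolated)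
Conditions: LiN(i-Pr)2, THF, −78 °C; MeI, −78 → −20 °C
Reagents that add atoms: iodomethane, CI
Why: Kinetic enolate alkylation; C10 is the only enolisable position because C4 is quaternary. The new centre is uncontrolled and becomes trigonal in step 5.

Step 5
Reactants: 6 C10-methyl ketone
Product: 8 enone with C5 ketone and C10(Me)=C1 (6-allyl-2,6-dimethyl-5-triethylsilyloxycyclohex-2-en-1-one), via trimethylsilyl enol ether 7 (not isolated)
Conditions: Me3SiOTf, Et3N, CH2Cl2, 0 °C; then Pd(OAc)2 (1.05 equiv), MeCN, rt
Reagents that add atoms: none
Why: Saegusa–Ito dehydrogenation; the silyl enol ether can form only towards C10, and β-hydride elimination from the palladium enolate towards the ring CH2 gives the endocyclic enone.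

Step 6
Reactants: 8 enone with C5 ketone and C10(Me)=C1
Product: 9 1,10-epoxy ketone (β-epoxide expected)
Conditions: 30% aq. H2O2, NaOH (cat.), MeOH, 0 °C
Reagents that add atoms: hydrogen peroxide, OO
Why: Weitz–Scheffer nucleophilic epoxidation of an α-methyl enone; attack at C1 trans to the 3α-silyloxy group is expected, but both new centres are lost by step 8, so the face is irrelevant.

Step 7
Reactants: 9 1,10-epoxy ketone
Product: 11 allylic alcohol with C1–OH and C5=C10(Me), via epoxy hydrazone 10 (not isolated)
Conditions: N2H4·H2O, AcOH (cat.), MeOH, 0 °C → rt, under argon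
Reagents that add atoms: none
Why: Wharton transposition: the epoxy hydrazone fragments with loss of N2, moving the oxygen from C5 to C1 and the double bond to C5=C10. Air is excluded so that diimide does not reduce the allyl group.

Step 8
Reactants: 11 allylic alcohol with C1–OH and C5=C10(Me)
Product: 12 transposed enone with C1 ketone and C10(Me)=C5 (4-allyl-2,4-dimethyl-5-triethylsilyloxycyclohex-2-en-1-one; 3α-OSiEt3; 4β-Me; 4α-allyl)
Conditions: Dess–Martin periodinane, CH2Cl2, rt
Reagents that add atoms: none
Why: Dess–Martin oxidation of a secondary allylic alcohol completes the 1,3-carbonyl transposition and removes the C1 stereocentre.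

Step 9
Reactants: 12 transposed enone; 13 4-bromo-1,1,1-trimethoxybutane (trimethyl 4-bromoorthobutyrate)
Product: 15 trimethylsilyl enol ether (C1(OSiMe3)=C10) carrying the 5β-(4,4,4-trimethoxybutyl) arm, via (4,4,4-trimethoxybutyl)magnesium bromide 14 (not isolated)
Conditions: 13, Mg, THF, rt; then CuBr·SMe2 (10 mol %), Me3SiCl, HMPA, 12, THF, −78 °C; Et3N quench
Reagents that add atoms: chlorotrimethylsilane, C[Si](C)(C)Cl
Why: Copper-catalysed conjugate addition of a Grignard reagent, accelerated by Me3SiCl, which copes with a β-carbon next to a quaternary centre. The nucleophile enters C5 axially, trans to the 3α-silyloxy group (position 5 of the cyclohexenone) and anti to the pseudoaxial allyl group, which puts the arm on the β face. The orthoester is inert to the Grignard reagent and to the next step, where an ester would not be.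

Step 10
Reactants: 15 trimethylsilyl enol ether; 16 tert-butyl bromoacetate
Product: 19 keto diester (C1 ketone; 3α-OSiEt3; 5β methyl butanoate arm; 10β-Me; 10α tert-butyl acetate arm), via lithium enolate 17 (not isolated), via orthoester keto ester 18 (not isolated)
Conditions: MeLi, THF, 0 °C; 16, HMPA, −78 → −20 °C; then pH 4 aq. citrate buffer, THF, 0 °C
Reagents that add atoms: water, O
Why: Cleavage of the silyl enol ether by MeLi gives the lithium enolate regiospecifically at C10; alkylation by the reactive α-bromo ester occurs anti to the adjacent C5 arm and creates the C10 quaternary centre with methyl β and the acetate arm α, so the two arms are trans. Mild aqueous acid then turns the orthoester into the methyl ester without touching the silyl ether.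

Step 11
Reactants: 19 keto diester
Product: 20 1α-alcohol
Conditions: LiBH(s-Bu)3, THF, −78 °C; AcOH quench at −78 °C
Reagents that add atoms: none
Why: Ketone reduction by a bulky trialkylborohydride from the less hindered β face (the α face carries the C10 acetate arm and the 3α-silyloxy group) gives the axial 1α-alcohol. Esters are inert at −78 °C, and the cold acidic quench keeps the alkoxide from lactonising onto C11.

Step 12
Reactants: 20 1α-alcohol
Product: 21 1α-tert-butyldimethylsilyl 3α-triethylsilyl bis-ether
Conditions: t-BuMe2SiOTf, 2,6-lutidine, CH2Cl2, −78 → −30 °C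
Reagents that add atoms: tert-butyldimethylsilyl triflate, CC(C)(C)[Si](C)(C)OS(=O)(=O)C(F)(F)F
Why: Silyl triflate silylation of a hindered secondary alcohol; the low temperature spares the tert-butyl ester.

Step 13
Reactants: 21 bis-silyl ether
Product: 22 3α-alcohol
Conditions: pyridinium p-toluenesulfonate (cat.), MeOH/CH2Cl2, 0 °C
Reagents that add atoms: none
Why: Acid-catalysed methanolysis removes the triethylsilyl ether, which is far more labile than the tert-butyldimethylsilyl ether; both esters are stable.

Step 14
Reactants: 22 3α-alcohol
Product: 24 ring A diester with 3β-chloride (key-step precursor), via 3α-triflate 23 (not isolated)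
Conditions: Tf2O, 2,6-lutidine, CH2Cl2, −60 °C; then Bu4NCl, −60 → 0 °C
Reagents that add atoms: tetrabutylammonium chloride, CCCC[N+](CCCC)(CCCC)CCCC.[Cl-]
Why: Sulfonate displacement with inversion (3α-O to 3β-Cl); triflate is the leaving group of choice at a neopentyl-type carbon, and a soluble chloride at low temperature is used to favour substitution over elimination. Inversion sets C3.

Step 15
Reactants: 24 ring A diester with 3β-chloride
Product: 26 trans-decalin diester (8α-CO2Me; 9β-CO2t-Bu; 3β-Cl; 1α-OSiMe2t-Bu), via dilithium bis-enolate 25 (not isolated)
Conditions: LiN(i-Pr)2 (2.3 equiv), THF, −78 → −40 °C; anhydrous CuCl2 (2.2 equiv) in DMF, −78 °C → rt, 0.005 M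
Reagents that add atoms: none
Why: Two equivalents of LiN(i-Pr)2 convert both ester arms of 24 into enolates (25); CuCl2 (divalent copper) removes one electron from one enolate to give an α-carbonyl radical or copper-bound enolate, which attacks the α-carbon of the second enolate, and a second equivalent oxidises the resulting radical anion to the succinate 26, each copper ending as monovalent CuCl. The closest known reaction type is the intramolecular oxidative coupling of diester bis-enolates to cycloalkane-1,2-dicarboxylates with copper dihalides or iodine. Ring B closes in the 6-exo mode (C8 onto C9) through a chair in which the C5 and C10 arms are the two equatorial, gauche substituents of ring A; because these arms are trans on ring A, only the trans-decalin can form. C8 is expected to carry its ester α (equatorial), since an axial ester there would be 1,3-diaxial to the C10 methyl group, and C9 its ester β (equatorial), since an α-ester would run into the axial 1α-silyloxy group. Neither new centre has to be controlled, because C8 becomes trigonal in step 16 and C9 is equilibrated in step 17. What the step does need is ring closure in preference to intermolecular coupling, α-chlorination and return of protons: high dilution serves the first, and the ring A chair with the 3β-chloride equatorial (the other chair would put the allyl group, both arms and the chloride axial) holds the two enolate carbons within bonding distance. Only one pairing of enolates is possible within the molecule, so the methyl and tert-butyl esters end up on C12 and C11 as required. The secondary chloride should survive because it is equatorial (no anti-periplanar hydrogen) and neopentylic.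

Step 16
Reactants: 26 trans-decalin diester
Product: 30 C8=C9 unsaturated diester, via lithium ester enolate 27 (not isolated), via α-phenylselenyl ester 28 (not isolated), via selenoxide 29 (not isolated)
Conditions: LiN(i-Pr)2 (1.1 equiv), THF, −78 °C; PhSeBr; then 30% H2O2, pyridine, CH2Cl2, 0 °C → rt
Reagents that add atoms: none
Why: Ester enolate selenenylation and selenoxide syn-elimination; the less hindered C8–H of the methyl ester is removed first. Elimination towards the more acidic H-9 is expected to dominate, and any C7=C8 isomer formed alongside is the product of step 17 and is carried forward.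

Step 17
Reactants: 30 C8=C9 unsaturated diester
Product: 31 C7=C8 enoate with 9β tert-butyl ester
Conditions: NaOMe (0.3 equiv), MeOH/THF, rt
Reagents that add atoms: none
Why: Base equilibration through the extended enolate: the tetrasubstituted C8=C9 alkene holds C11 in the plane beside C1 and its silyloxy group, so the double bond should move to C7=C8, as in the base isomerisation of drimane-type ene-diesters. C9 is then protonated to the equatorial 9β-ester, the 9α-epimer being syn-pentane to the 1α-silyloxy group; the tert-butyl ester resists methoxide.

Step 18
Reactants: 31 C7=C8 enoate with 9β tert-butyl ester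
Product: 33 C11 carboxylic acid, via trimethylsilyl ester 32 (not isolated)
Conditions: Me3SiOTf, 2,6-lutidine, CH2Cl2, 0 °C; then H2O
Reagents that add atoms: none
Why: Silyl triflate cleavage of a tert-butyl ester (loss of 2-methylpropene) to the silyl ester, which hydrolyses on work-up; the methyl enoate and the silyl ether are not affected.

Step 19
Reactants: 33 C11 carboxylic acid
Product: 35 C11 aldehyde (4α-allyl; 1α-OSiMe2t-Bu), via acid chloride 34 (not isolated)
Conditions: (COCl)2, DMF (cat.), CH2Cl2, 0 °C; then LiAlH(Ot-Bu)3 (1.05 equiv), THF, −78 °C
Reagents that add atoms: none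
Why: Acid chloride formation and reduction with the hindered hydride LiAlH(Ot-Bu)3, which stops at the aldehyde and leaves the enoate alone. The alcohol level is avoided on purpose, because a C11 alcohol would lactonise onto C12 and a borane reduction would hydroborate the allyl group.

Step 20
Reactants: 35 C11 aldehyde; 36 2-methylbut-3-en-2-ol
Product: 37 1-O-silylated target with the (E)-4-hydroxy-4-methylpent-2-enyl chain
Conditions: 36 (8 equiv), second-generation Grubbs catalyst RuCl2(=CHPh)(H2IMes)(PCy3) (5 mol %), CH2Cl2, 40 °C
Reagents that add atoms: none
Why: Olefin cross-metathesis between a terminal alkene and a tertiary allylic alcohol that homodimerises slowly; this pairing gives the E-disubstituted alkene, and the trisubstituted enoate and the aldehyde are inert to the catalyst.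

Step 21
Reactants: 37 1-O-silylated target
Product: 38 target, methyl (1α-hydroxy-3β-chloro-9β-formyl) C7=C8 enoate, CNP0167913.1
Conditions: HF·pyridine, pyridine, THF, 0 °C → rt
Reagents that add atoms: none
Why: Fluoride-mediated cleavage of the silyl ether under buffered, weakly acidic conditions; basic fluoride sources are avoided because H-9 is acidic and the 9α-epimer would be trapped as a lactol.

## Compound list

1 | 2-methylcyclohexane-1,3-dione | CC1C(=O)CCCC1=O | starting material
2 | 2-methyl-2-(prop-2-enyl)cyclohexane-1,3-dione | C=CCC1(C)C(=O)CCCC1=O | intermediate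
3 | (2R,3R)-3-hydroxy-2-methyl-2-(prop-2-enyl)cyclohexan-1-one (C5 ketone, 3α-OH, 4β-Me, 4α-allyl) | O=C1[C@](C)(CC=C)[C@H](O)CCC1 | intermediate
4 | (2R,3R)-2-methyl-2-(prop-2-enyl)-3-(triethylsilyloxy)cyclohexan-1-one | O=C1[C@](C)(CC=C)[C@H](O[Si](CC)(CC)CC)CCC1 | intermediate
5 | lithium enolate of 4 (C5–OLi, C5=C10) | [Li]OC=1[C@](C)(CC=C)[C@H](O[Si](CC)(CC)CC)CCC=1 | intermediate
6 | C10-methyl ketone, both C10 epimers | O=C1[C@](C)(CC=C)[C@H](O[Si](CC)(CC)CC)CCC1C | intermediate
7 | trimethylsilyl enol ether of 6 | C[Si](C)(C)OC=1[C@](C)(CC=C)[C@H](O[Si](CC)(CC)CC)CCC=1C | intermediate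
8 | enone, C5 ketone, C10(Me)=C1 | O=C1[C@](C)(CC=C)[C@H](O[Si](CC)(CC)CC)CC=C1C | intermediate
9 | 1β,10β-epoxy ketone | O=C1[C@](C)(CC=C)[C@H](O[Si](CC)(CC)CC)C[C@H]2O[C@@]12C | intermediate
10 | hydrazone of 9 | NN=C1[C@](C)(CC=C)[C@H](O[Si](CC)(CC)CC)C[C@H]2O[C@@]12C | intermediate
11 | allylic alcohol, 1β-OH, C5=C10(Me) | CC1=C[C@](C)(CC=C)[C@H](O[Si](CC)(CC)CC)C[C@H]1O | intermediate
12 | transposed enone, C1 ketone, C10(Me)=C5, 3α-OSiEt3, 4β-Me, 4α-allyl | CC1=C[C@](C)(CC=C)[C@H](O[Si](CC)(CC)CC)CC1=O | intermediate
13 | 4-bromo-1,1,1-trimethoxybutane | COC(OC)(OC)CCCBr | starting material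
14 | (4,4,4-trimethoxybutyl)magnesium bromide | COC(OC)(OC)CCC[Mg]Br | intermediate
15 | trimethylsilyl enol ether C1(OSiMe3)=C10 with 5β-(4,4,4-trimethoxybutyl) arm | COC(OC)(OC)CCC[C@H]1[C@](C)(CC=C)[C@H](O[Si](CC)(CC)CC)CC(O[Si](C)(C)C)=C1C | intermediate
16 | tert-butyl bromoacetate | CC(C)(C)OC(=O)CBr | starting material
17 | lithium enolate from 15 | COC(OC)(OC)CCC[C@H]1[C@](C)(CC=C)[C@H](O[Si](CC)(CC)CC)CC(O[Li])=C1C | intermediate
18 | orthoester keto ester (10β-Me, 10α-CH2CO2t-Bu) | COC(OC)(OC)CCC[C@H]1[C@](C)(CC=C)[C@H](O[Si](CC)(CC)CC)CC(=O)[C@]1(C)CC(=O)OC(C)(C)C | intermediate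
19 | keto diester (C1 ketone, 3α-OSiEt3) | COC(=O)CCC[C@H]1[C@](C)(CC=C)[C@H](O[Si](CC)(CC)CC)CC(=O)[C@]1(C)CC(=O)OC(C)(C)C | intermediate
20 | 1α-alcohol | COC(=O)CCC[C@H]1[C@](C)(CC=C)[C@H](O[Si](CC)(CC)CC)C[C@H](O)[C@]1(C)CC(=O)OC(C)(C)C | intermediate
21 | 1α-OSiMe2t-Bu, 3α-OSiEt3 diester | COC(=O)CCC[C@H]1[C@](C)(CC=C)[C@H](O[Si](CC)(CC)CC)C[C@H](O[Si](C)(C)C(C)(C)C)[C@]1(C)CC(=O)OC(C)(C)C | intermediate
22 | 3α-alcohol | COC(=O)CCC[C@H]1[C@](C)(CC=C)[C@H](O)C[C@H](O[Si](C)(C)C(C)(C)C)[C@]1(C)CC(=O)OC(C)(C)C | intermediate
23 | 3α-triflate | COC(=O)CCC[C@H]1[C@](C)(CC=C)[C@H](OS(=O)(=O)C(F)(F)F)C[C@H](O[Si](C)(C)C(C)(C)C)[C@]1(C)CC(=O)OC(C)(C)C | intermediate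
24 | ring A diester, 3β-chloride, 1α-OSiMe2t-Bu (key-step precursor) | COC(=O)CCC[C@H]1[C@](C)(CC=C)[C@@H](Cl)C[C@H](O[Si](C)(C)C(C)(C)C)[C@]1(C)CC(=O)OC(C)(C)C | intermediate
25 | dilithium bis-enolate of 24 | COC(O[Li])=CCC[C@H]1[C@](C)(CC=C)[C@@H](Cl)C[C@H](O[Si](C)(C)C(C)(C)C)[C@]1(C)C=C(O[Li])OC(C)(C)C | intermediate
26 | trans-decalin 8α-methyl 9β-tert-butyl diester (key-step product) | COC(=O)[C@@H]1CC[C@H]2[C@](C)(CC=C)[C@@H](Cl)C[C@H](O[Si](C)(C)C(C)(C)C)[C@]2(C)[C@H]1C(=O)OC(C)(C)C | intermediate
27 | lithium enolate of 26 at C8 | COC(O[Li])=C1CC[C@H]2[C@](C)(CC=C)[C@@H](Cl)C[C@H](O[Si](C)(C)C(C)(C)C)[C@]2(C)[C@H]1C(=O)OC(C)(C)C | intermediate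
28 | 8α-phenylselenyl diester | COC(=O)[C@@]1([Se]c3ccccc3)CC[C@H]2[C@](C)(CC=C)[C@@H](Cl)C[C@H](O[Si](C)(C)C(C)(C)C)[C@]2(C)[C@H]1C(=O)OC(C)(C)C | intermediate
29 | selenoxide of 28 | COC(=O)[C@@]1([Se](=O)c3ccccc3)CC[C@H]2[C@](C)(CC=C)[C@@H](Cl)C[C@H](O[Si](C)(C)C(C)(C)C)[C@]2(C)[C@H]1C(=O)OC(C)(C)C | intermediate
30 | C8=C9 unsaturated diester | COC(=O)C=1CC[C@H]2[C@](C)(CC=C)[C@@H](Cl)C[C@H](O[Si](C)(C)C(C)(C)C)[C@]2(C)C=1C(=O)OC(C)(C)C | intermediate
31 | C7=C8 enoate, 9β tert-butyl ester | COC(=O)C1=CC[C@H]2[C@](C)(CC=C)[C@@H](Cl)C[C@H](O[Si](C)(C)C(C)(C)C)[C@]2(C)[C@H]1C(=O)OC(C)(C)C | intermediate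
32 | C11 trimethylsilyl ester | COC(=O)C1=CC[C@H]2[C@](C)(CC=C)[C@@H](Cl)C[C@H](O[Si](C)(C)C(C)(C)C)[C@]2(C)[C@H]1C(=O)O[Si](C)(C)C | intermediate
33 | C11 carboxylic acid | COC(=O)C1=CC[C@H]2[C@](C)(CC=C)[C@@H](Cl)C[C@H](O[Si](C)(C)C(C)(C)C)[C@]2(C)[C@H]1C(=O)O | intermediate
34 | C11 acid chloride | COC(=O)C1=CC[C@H]2[C@](C)(CC=C)[C@@H](Cl)C[C@H](O[Si](C)(C)C(C)(C)C)[C@]2(C)[C@H]1C(=O)Cl | intermediate
35 | C11 aldehyde, 4α-allyl, 1α-OSiMe2t-Bu | COC(=O)C1=CC[C@H]2[C@](C)(CC=C)[C@@H](Cl)C[C@H](O[Si](C)(C)C(C)(C)C)[C@]2(C)[C@H]1C=O | intermediate
36 | 2-methylbut-3-en-2-ol | CC(C)(O)C=C | starting material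
37 | 1-O-(tert-butyldimethylsilyl) target | COC(=O)C1=CC[C@H]2[C@](C)(C/C=C/C(C)(C)O)[C@@H](Cl)C[C@H](O[Si](C)(C)C(C)(C)C)[C@]2(C)[C@H]1C=O | intermediate
38 | CNP0167913.1 | COC(=O)C1=CC[C@H]2[C@](C)(C/C=C/C(C)(C)O)[C@@H](Cl)C[C@H](O)[C@]2(C)[C@H]1C=O | target

## Step count and weak points

Total: 21 steps. Longest linear sequence: 21 steps, from 1 to 38; 13, 16 and 36 are bought.

**Step 15 (key step).** The likely failure is that the bis-enolate is consumed by other channels before the ring closes: intermolecular coupling, α-chlorination of one enolate, or return of protons from diisopropylamine. Enolisation at the hindered C9 methylene may also be incomplete. Fallback, from 24 back to 26: the bis-enolate is trapped with Me3SiCl as the bis(trimethylsilyl ketene acetal) F1, freed from amine and salts, and closed with TiCl4 in CH2Cl2 at −78 °C. This is the oxidative coupling of ketene silyl acetals to succinates, in which the C–C bond forms between titanium-bound enolates (tetravalent titanium is reduced) and no proton source or free oxidant is present.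

**Step 14.** Elimination towards C2 (the axial leaving group has an anti-periplanar hydrogen) or a cationic 1,2-shift from C4 may win over substitution at this neopentyl-type carbon; in the monocycle the ring may also flip to a chair in which the axial C5 arm blocks the backside. Fallback, from 21 back to 26: the ring is closed first under the conditions of step 15, through the dilithium bis-enolate F2 to the trans-decalin 3α-triethylsilyl ether F3. Methanolysis gives the 3α-alcohol F4, and the triflate F5 is displaced with Bu4NCl on the rigid decalin, where the leaving group is locked axial and the C5 substituent is tied back in ring B.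

**Step 11.** Facial selectivity may be poor, because ring A of 19 has two chairs of similar energy and each exposes a different face of the C1 carbonyl to a bulky hydride. Fallback, from 19 to 20: catalyst-controlled reduction with (R)-2-methyl-CBS-oxazaborolidine and catecholborane. Here the choice of face rests on the size difference between quaternary C10 and the C2 methylene, not on the ring conformation; no new compound is involved.

**Step 7.** Hydrazone formation at the C5 carbonyl, which lies between quaternary C4 and the epoxide carbon, may be slow enough for hydrazine to open the epoxide or reduce the allyl group instead. Fallback, from 6 back to 12: the lithium enolate F6 is O-triflated with PhNTf2 to the enol triflate F7, which is reduced with Pd(OAc)2, PPh3, HCO2H and Bu3N to the trisubstituted alkene F8. Allylic oxidation with CrO3·3,5-dimethylpyrazole at C1, the only ring position next to the double bond that bears hydrogen, gives 12.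

**Step 21.** Cleavage of the hindered axial silyl ether may be slow, and long exposure to acid can epimerise C9 (followed by lactol closure), move the double bond into conjugation with the aldehyde or ionise the tertiary allylic alcohol. Fallback, from 31 back to 38: the silyl group is exchanged before the aldehyde exists.
- HF·pyridine on the robust diester gives the alcohol F9, and Et3SiOTf with 2,6-lutidine gives the triethylsilyl ether F10.
- Steps 18 to 20 are repeated (with pyridine added in the acid chloride step): trimethylsilyl ester F11, acid F12, acid chloride F13, aldehyde F14 and metathesis product F15.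
- AcOH/THF/H2O at rt then frees the hydroxyl under much milder conditions.

## Further compounds

F1 | step 15 | bis(trimethylsilyl ketene acetal) of 24 | COC(O[Si](C)(C)C)=CCC[C@H]1[C@](C)(CC=C)[C@@H](Cl)C[C@H](O[Si](C)(C)C(C)(C)C)[C@]1(C)C=C(O[Si](C)(C)C)OC(C)(C)C
F2 | step 14 | dilithium bis-enolate of 21 | COC(O[Li])=CCC[C@H]1[C@](C)(CC=C)[C@H](O[Si](CC)(CC)CC)C[C@H](O[Si](C)(C)C(C)(C)C)[C@]1(C)C=C(O[Li])OC(C)(C)C
F3 | step 14 | trans-decalin diester with 3α-triethylsilyloxy group | COC(=O)[C@@H]1CC[C@H]2[C@](C)(CC=C)[C@H](O[Si](CC)(CC)CC)C[C@H](O[Si](C)(C)C(C)(C)C)[C@]2(C)[C@H]1C(=O)OC(C)(C)C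
F4 | step 14 | trans-decalin diester 3α-alcohol | COC(=O)[C@@H]1CC[C@H]2[C@](C)(CC=C)[C@H](O)C[C@H](O[Si](C)(C)C(C)(C)C)[C@]2(C)[C@H]1C(=O)OC(C)(C)C
F5 | step 14 | trans-decalin diester 3α-triflate | COC(=O)[C@@H]1CC[C@H]2[C@](C)(CC=C)[C@H](OS(=O)(=O)C(F)(F)F)C[C@H](O[Si](C)(C)C(C)(C)C)[C@]2(C)[C@H]1C(=O)OC(C)(C)C
F0 | step 11 | none | none
F6 | step 7 | lithium enolate of 6 | [Li]OC=1[C@](C)(CC=C)[C@H](O[Si](CC)(CC)CC)CCC=1C
F7 | step 7 | enol triflate of 6 | O=S(=O)(OC=1[C@](C)(CC=C)[C@H](O[Si](CC)(CC)CC)CCC=1C)C(F)(F)F
F8 | step 7 | trisubstituted alkene C5=C10(Me) | CC1=C[C@](C)(CC=C)[C@H](O[Si](CC)(CC)CC)CC1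
F9 | step 21 | 1α-hydroxy C7=C8 enoate tert-butyl ester | COC(=O)C1=CC[C@H]2[C@](C)(CC=C)[C@@H](Cl)C[C@H](O)[C@]2(C)[C@H]1C(=O)OC(C)(C)C
F10 | step 21 | 1α-triethylsilyl ether of F9 | COC(=O)C1=CC[C@H]2[C@](C)(CC=C)[C@@H](Cl)C[C@H](O[Si](CC)(CC)CC)[C@]2(C)[C@H]1C(=O)OC(C)(C)C
F11 | step 21 | C11 trimethylsilyl ester, 1α-OSiEt3 | COC(=O)C1=CC[C@H]2[C@](C)(CC=C)[C@@H](Cl)C[C@H](O[Si](CC)(CC)CC)[C@]2(C)[C@H]1C(=O)O[Si](C)(C)C
F12 | step 21 | C11 acid, 1α-OSiEt3 | COC(=O)C1=CC[C@H]2[C@](C)(CC=C)[C@@H](Cl)C[C@H](O[Si](CC)(CC)CC)[C@]2(C)[C@H]1C(=O)O
F13 | step 21 | C11 acid chloride, 1α-OSiEt3 | COC(=O)C1=CC[C@H]2[C@](C)(CC=C)[C@@H](Cl)C[C@H](O[Si](CC)(CC)CC)[C@]2(C)[C@H]1C(=O)Cl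
F14 | step 21 | C11 aldehyde, 1α-OSiEt3, 4α-allyl | COC(=O)C1=CC[C@H]2[C@](C)(CC=C)[C@@H](Cl)C[C@H](O[Si](CC)(CC)CC)[C@]2(C)[C@H]1C=O
F15 | step 21 | 1-O-(triethylsilyl) target | COC(=O)C1=CC[C@H]2[C@](C)(C/C=C/C(C)(C)O)[C@@H](Cl)C[C@H](O[Si](CC)(CC)CC)[C@]2(C)[C@H]1C=O
A1 | alternative 1 | trans-fused octalin aldehyde (C6=C7 alkene, C1 ketone, 3β-silyl ether, C12 as PMB ether) | COc3ccc(COC[C@H]1C=C[C@H]2[C@](C)(CC=C)[C@@H](O[Si](C)(C)C(C)(C)C)CC(=O)[C@]2(C)[C@H]1C=O)cc3
A2 | alternative 2 | tricyclic lactone with C5=C6 and C8=C9 alkenes | COC(=O)C1=C2C(=O)O[C@H]3C[C@@H](O[Si](C)(C)C(C)(C)C)[C@@](C)(CC=C)C(=CC1)[C@@]23C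
A3 | alternative 3 | trans-decalin 1α-ol 3β-chloride with C8 enol triflate | O=S(=O)(OC1=CC[C@H]2[C@](C)(CC(=O)OCC)[C@@H](Cl)C[C@H](O)[C@]2(C)[C@H]1CO[Si](c1ccccc1)(c1ccccc1)C(C)(C)C)C(F)(F)F
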